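**Assumption:** the SMILES is read as the 6R upper chain, all-E alkenes and a cis-4,5-diol (4S,5R; cyclohex-2-en-1-one numbering: C1 = C=O, C2 = C–N, C4 = tertiary carbinol, C5 = CHOH). The glutaconaldehyde potassium salt, the two phosphoranes, triphenylphosphine dibromide and p-tolyl 2-(trimethylsilyl)ethynyl sulfone are taken as catalogue items.

## Retrosynthetic overview

1. Last bond: Stille union (C2''–C3'' of the triene) of a ring-bound (E)-vinylstannane with the (2E,4E)-5-bromodienamide of the aminocyclopentenone unit; the stannane comes from a C4-ethynyl group.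
2. C2–N bond: copper-catalysed coupling of the 2-iodoenone with (2E,4E,6R)-2,4,6-trimethyldeca-2,4-dienamide.
3. Key C4–C bond: light-driven hydrogen-atom-transfer alkynylation of the C4–H of the quinic-acid-derived enone acetonide, with retention enforced by the cis-fused dioxolane, so C5 (from quinic acid) sets C4.
4. Side chains: (S)-3-bromo-2-methylpropan-1-ol → (R)-2-methylhexanal → two Wittig reactions → amide; cyclopentane-1,3-dione → aminoenol; glutaconaldehyde salt → bromodienoic acid.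
5. Rings: both carbocycles are bought (quinic acid, cyclopentane-1,3-dione). Only a temporary lactone (closed in step 10, opened in step 11) and a temporary dioxolane (closed in step 10, opened in step 16) are formed.

## Route

Step 1
Reactants: 1 (S)-3-bromo-2-methylpropan-1-ol
Product: 2 (R)-2-methylhexan-1-ol
Conditions: n-PrMgBr (3 equiv), Li2CuCl4 (3 mol %), THF, −78 °C → rt; aq NH4Cl
Reagents that add atoms: n-propylmagnesium bromide, CCC[Mg]Br
Why: Copper-catalysed Kochi-type sp3–sp3 cross-coupling of the primary bromide (the first equivalent of Grignard only deprotonates the OH); the stereocentre is untouched and the descriptor changes from S to R only because CH2Br becomes the lower-ranking butyl group.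

Step 2
Reactants: 2 (R)-2-methylhexan-1-ol
Product: 4 (2E,4R)-2,4-dimethyloct-2-enal, via (R)-2-methylhexanal 3 (not isolated)
Conditions: Dess–Martin periodinane, NaHCO3, ClCH2CH2Cl, 0 °C → rt; then Ph3P=C(CH3)CHO, 70 °C
Reagents that add atoms: 2-(triphenylphosphoranylidene)propanal, CC(C=O)=P(c1ccccc1)(c1ccccc1)c1ccccc1
Why: Buffered Dess–Martin oxidation gives the epimerisable aldehyde, which is consumed in the same flask by Wittig olefination with the stabilised formyl ylide to give the (E)-trisubstituted enal; C4 is the bought centre.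

Step 3
Reactants: 4 (2E,4R)-2,4-dimethyloct-2-enal
Product: 5 ethyl (2E,4E,6R)-2,4,6-trimethyldeca-2,4-dienoate
Conditions: Ph3P=C(CH3)CO2Et, toluene, 90 °C
Reagents that add atoms: ethyl 2-(triphenylphosphoranylidene)propanoate, CCOC(=O)C(C)=P(c1ccccc1)(c1ccccc1)c1ccccc1
Why: Wittig olefination with the stabilised ester ylide is (E)-selective for the new trisubstituted alkene and leaves the allylic stereocentre alone.

Step 4
Reactants: 5 ethyl (2E,4E,6R)-2,4,6-trimethyldeca-2,4-dienoate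
Product: 6 (2E,4E,6R)-2,4,6-trimethyldeca-2,4-dienamide
Conditions: AlMe3, NH4Cl, toluene, 0 → 50 °C; aq HCl work-up
Reagents that add atoms: ammonium chloride, [NH4+].[Cl-]
Why: Weinreb-type aminolysis by the aluminium amide formed from AlMe3 and NH4Cl converts the hindered conjugated ester directly into the primary amide without touching the diene or C6.

Step 5
Reactants: 7 cyclopentane-1,3-dione
Product: 8 2-(hydroxyimino)cyclopentane-1,3-dione
Conditions: NaNO2, aq HCl, 0 °C
Reagents that add atoms: sodium nitrite, [Na+].[O-]N=O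
Why: Electrophilic nitrosation of the fully enolised 1,3-dione at C2, followed by tautomerisation to the oxime.

Step 6
Reactants: 8 2-(hydroxyimino)cyclopentane-1,3-dione
Product: 9 2-amino-3-hydroxycyclopent-2-en-1-one hydrochloride
Conditions: H2 (3 atm), Pd/C, HCl, EtOH, rt
Reagents that add atoms: hydrogen chloride, Cl
Why: Catalytic hydrogenation of the oxime in acid gives the 2-amino-1,3-dione, isolated as its stable enolised hydrochloride.

Step 7
Reactants: 10 potassium (1E,3E)-5-oxopenta-1,3-dien-1-olate (glutaconaldehyde potassium salt)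
Product: 11 (2E,4E)-5-bromopenta-2,4-dienal
Conditions: Ph3PBr2, CH2Cl2, 0 °C → rt
Reagents that add atoms: triphenylphosphine dibromide, BrP(Br)(c1ccccc1)(c1ccccc1)c1ccccc1
Why: Deoxybromination of the vinylogous carboxylate (oxyphosphonium activation, then addition–elimination by bromide) gives the thermodynamically preferred (2E,4E)-bromodienal.

Step 8
Reactants: 11 (2E,4E)-5-bromopenta-2,4-dienal
Product: 12 (2E,4E)-5-bromopenta-2,4-dienoic acid
Conditions: NaClO2, NaH2PO4, 2-methylbut-2-ene, t-BuOH/H2O, 0 °C → rt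
Reagents that add atoms: sodium chlorite, [Na+].[O-]Cl=O
Why: Pinnick oxidation converts the enal into the acid without touching the vinyl bromide or the diene geometry.

Step 9
Reactants: 12 (2E,4E)-5-bromopenta-2,4-dienoic acid; 9 2-amino-3-hydroxycyclopent-2-en-1-one hydrochloride
Product: 14 (2E,4E)-5-bromo-N-(2-hydroxy-5-oxocyclopent-1-en-1-yl)penta-2,4-dienamide, via dienoyl chloride 13 (not isolated)
Conditions: (COCl)2, DMF (cat.), CH2Cl2, 0 °C → rt, evaporate; then 9, Et3N, CH2Cl2/THF, −20 °C → rt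
Reagents that add atoms: none
Why: Acid chloride formation and N-acylation of the amine freed in the flask (amide formation); any O-acyl enol ester passes its acyl group on to nitrogen.

Step 10
Reactants: 15 (−)-quinic acid
Product: 16 3,4-O-isopropylidene-1,5-quinide (quinic acid 1,5-lactone 3,4-acetonide)
Conditions: Me2C(OMe)2, TsOH·H2O (cat.), acetone, reflux
Reagents that add atoms: 2,2-dimethoxypropane, COC(C)(C)OC
Why: Acid-catalysed lactonisation of the cis 1-CO2H/5-OH pair and acetalisation of the cis-3,4-diol; no stereocentre changes.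

Step 11
Reactants: 16 3,4-O-isopropylidene-1,5-quinide
Product: 18 (3R,4S,5R)-3-hydroxy-4,5-(isopropylidenedioxy)cyclohexan-1-one, via reduced triol 17 (not isolated)
Conditions: NaBH4, EtOH, 0 °C → rt; AcOH quench; then NaIO4, pH 7 phosphate buffer, 0 °C
Reagents that add atoms: none
Why: NaBH4 reduces the α-hydroxy lactone to the 1,2-diol, which periodate cleaves (glycol cleavage) to the ketone; the three ring carbinol centres from quinic acid are untouched.

Step 12
Reactants: 18 (3R,4S,5R)-3-hydroxy-4,5-(isopropylidenedioxy)cyclohexan-1-one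
Product: 20 (4S,5R)-4,5-(isopropylidenedioxy)cyclohex-2-en-1-one, via keto mesylate 19 (not isolated)
Conditions: MsCl, Et3N, CH2Cl2, 0 °C → rt
Reagents that add atoms: none
Why: Mesylation of the β-hydroxy ketone and E1cB elimination give the conjugated enone; C4 and C5 keep the quinic acid configuration.

Step 13
Reactants: 20 (4S,5R)-4,5-(isopropylidenedioxy)cyclohex-2-en-1-one
Product: 21 (4R,5R)-4,5-(isopropylidenedioxy)-4-[(trimethylsilyl)ethynyl]cyclohex-2-en-1-one
Conditions: p-tolyl 2-(trimethylsilyl)ethynyl sulfone (1.5 equiv), (Bu4N)4[W10O32] (2 mol %), NaHCO3, degassed MeCN, 390 nm LEDs, 20 °C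
Reagents that add atoms: p-tolyl 2-(trimethylsilyl)ethynyl sulfone, Cc1ccc(cc1)S(=O)(=O)C#C[Si](C)(C)C
Why: Proposed new method: photoexcited decatungstate abstracts the weakest and most hydridic hydrogen of 20 (C4–H, allylic and α-oxygenated); the delocalised radical is trapped at its nucleophilic alkoxy-bearing terminus C4 (polarity-matched with the electron-poor sulfonyl alkyne, and attack at C2 would give up enone conjugation) by α-addition and β-scission of the tosyl radical, which the reduced polyoxometalate turns over; because C4 stays tied into the cis-fused dioxolane, the new bond forms only anti to the C5–O bond (the other face would give a strained trans-fused acetonide), so C–H is replaced with retention and the quinic-acid C5 centre sets the quaternary C4; the closest known reactions are benzophenone- or decatungstate-mediated C(sp3)–H alkynylations of ethers with 1-sulfonyl-2-silylacetylenes, not yet shown for a tertiary γ-C–H of an enone or with transfer of configuration through a ring-fused acetonide.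

Step 14
Reactants: 21 (4R,5R)-4,5-(isopropylidenedioxy)-4-[(trimethylsilyl)ethynyl]cyclohex-2-en-1-one
Product: 22 (4R,5R)-2-iodo-4,5-(isopropylidenedioxy)-4-[(trimethylsilyl)ethynyl]cyclohex-2-en-1-one
Conditions: I2, pyridine/CH2Cl2 (1:1), 0 °C → rt, dark
Reagents that add atoms: iodine, [I][I]
Why: Baylis–Hillman-type α-iodination of the enone (pyridine conjugate addition, enolate iodination, elimination); no stereocentre is involved and the C-silyl alkyne is inert.

Step 15
Reactants: 22 (4R,5R)-2-iodo-4,5-(isopropylidenedioxy)-4-[(trimethylsilyl)ethynyl]cyclohex-2-en-1-one; 6 (2E,4E,6R)-2,4,6-trimethyldeca-2,4-dienamide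
Product: 23 (2E,4E,6R)-N-{(3R,4R)-3,4-(isopropylidenedioxy)-6-oxo-3-[(trimethylsilyl)ethynyl]cyclohex-1-en-1-yl}-2,4,6-trimethyldeca-2,4-dienamide
Conditions: CuI (20 mol %), MeNHCH2CH2NHMe (40 mol %), Cs2CO3, THF, 55 °C
Reagents that add atoms: none
Why: Copper-catalysed Goldberg-type N-vinylation of the primary amide by the α-iodoenone forms the C2–N bond; the silyl cap keeps the alkyne from forming a copper acetylide.

Step 16
Reactants: 23 (2E,4E,6R)-N-{(3R,4R)-3,4-(isopropylidenedioxy)-6-oxo-3-[(trimethylsilyl)ethynyl]cyclohex-1-en-1-yl}-2,4,6-trimethyldeca-2,4-dienamide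
Product: 25 (2E,4E,6R)-N-[(3R,4R)-3-ethynyl-3,4-dihydroxy-6-oxocyclohex-1-en-1-yl]-2,4,6-trimethyldeca-2,4-dienamide, via desilylated acetonide 24 (not isolated)
Conditions: Bu4NF, AcOH, THF, 0 °C; then 1 M aq HCl, rt
Reagents that add atoms: none
Why: Buffered fluoride cleaves the alkynyl C–Si bond and aqueous acid then hydrolyses the acetonide at its ketal carbon, so the C–O bonds at both carbinol centres and their configurations are kept.

Step 17
Reactants: 25 (2E,4E,6R)-N-[(3R,4R)-3-ethynyl-3,4-dihydroxy-6-oxocyclohex-1-en-1-yl]-2,4,6-trimethyldeca-2,4-dienamide; 14 (2E,4E)-5-bromo-N-(2-hydroxy-5-oxocyclopent-1-en-1-yl)penta-2,4-dienamide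
Product: 27 (2E,4E,6R)-N-[(3S,4R)-3,4-dihydroxy-3-{(1E,3E,5E)-7-[(2-hydroxy-5-oxocyclopent-1-en-1-yl)amino]-7-oxohepta-1,3,5-trien-1-yl}-6-oxocyclohex-1-en-1-yl]-2,4,6-trimethyldeca-2,4-dienamide (CNP0117968.3), via vinylstannane 26 (not isolated)
Conditions: Bu3SnH (1.1 equiv), PdCl2(PPh3)2 (5 mol %), THF, 0 °C; then 14, DMF, rt, dark
Reagents that add atoms: none
Why: Palladium-catalysed syn-hydrostannation puts tin on the unhindered alkyne terminus to give the (E)-vinylstannane, and Stille coupling with the (E,E)-dienyl bromide forms the C2''–C3'' bond with retention of every alkene geometry; the ring descriptor changes from 3R to 3S only through CIP ranking.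

## Compound list

1 | (S)-3-bromo-2-methylpropan-1-ol | OC[C@H](C)CBr | starting material
2 | (R)-2-methylhexan-1-ol | OC[C@H](C)CCCC | intermediate
3 | (R)-2-methylhexanal (not isolated) | O=C[C@H](C)CCCC | intermediate
4 | (2E,4R)-2,4-dimethyloct-2-enal | CCCC[C@@H](C)/C=C(\C)C=O | intermediate
5 | ethyl (2E,4E,6R)-2,4,6-trimethyldeca-2,4-dienoate | CCCC[C@@H](C)/C=C(C)/C=C(\C)C(=O)OCC | intermediate
6 | (2E,4E,6R)-2,4,6-trimethyldeca-2,4-dienamide | CCCC[C@@H](C)/C=C(C)/C=C(\C)C(N)=O | intermediate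
7 | cyclopentane-1,3-dione | O=C1CCC(=O)C1 | starting material
8 | 2-(hydroxyimino)cyclopentane-1,3-dione | ON=C1C(=O)CCC1=O | intermediate
9 | 2-amino-3-hydroxycyclopent-2-en-1-one hydrochloride | Cl.NC1=C(O)CCC1=O | intermediate
10 | potassium (1E,3E)-5-oxopenta-1,3-dien-1-olate (glutaconaldehyde potassium salt) | [K+].[O-]/C=C/C=C/C=O | starting material
11 | (2E,4E)-5-bromopenta-2,4-dienal | O=C/C=C/C=C/Br | intermediate
12 | (2E,4E)-5-bromopenta-2,4-dienoic acid | OC(=O)/C=C/C=C/Br | intermediate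
13 | (2E,4E)-5-bromopenta-2,4-dienoyl chloride (not isolated) | ClC(=O)/C=C/C=C/Br | intermediate
14 | (2E,4E)-5-bromo-N-(2-hydroxy-5-oxocyclopent-1-en-1-yl)penta-2,4-dienamide | O=C(/C=C/C=C/Br)NC1=C(O)CCC1=O | intermediate
15 | (−)-quinic acid, (1S,3R,4S,5R)-1,3,4,5-tetrahydroxycyclohexane-1-carboxylic acid | OC(=O)[C@]1(O)C[C@@H](O)[C@@H](O)[C@H](O)C1 | starting material
16 | 3,4-O-isopropylidene-1,5-quinide (1-CO2H lactonised onto 5-OH, cis-3,4-diol as acetonide, centres as in quinic acid) | O=C1O[C@@H]2C[C@@]1(O)C[C@H]3OC(C)(C)O[C@@H]23 | intermediate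
17 | 1-(hydroxymethyl)-3,4-O-isopropylidene-cyclohexane-1,3,4,5-tetrol (lactone of 16 reduced to CH2OH and 5-OH, centres as in quinic acid; not isolated) | OC[C@]1(O)C[C@H]2OC(C)(C)O[C@H]2[C@H](O)C1 | intermediate
18 | (3R,4S,5R)-3-hydroxy-4,5-(isopropylidenedioxy)cyclohexan-1-one | O=C1C[C@H]2OC(C)(C)O[C@H]2[C@H](O)C1 | intermediate
19 | 3-O-methanesulfonate of 18, (3R,4R,5R)-4,5-(isopropylidenedioxy)-3-(mesyloxy)cyclohexan-1-one (not isolated) | O=C1C[C@H]2OC(C)(C)O[C@H]2[C@H](OS(C)(=O)=O)C1 | intermediate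
20 | (4S,5R)-4,5-(isopropylidenedioxy)cyclohex-2-en-1-one | O=C1C=C[C@@H]2OC(C)(C)O[C@@H]2C1 | intermediate
21 | (4R,5R)-4,5-(isopropylidenedioxy)-4-[(trimethylsilyl)ethynyl]cyclohex-2-en-1-one (cis-fused acetonide, alkynyl trans to the C5–O bond) | O=C1C=C[C@]2(C#C[Si](C)(C)C)OC(C)(C)O[C@@H]2C1 | intermediate
22 | (4R,5R)-2-iodo-4,5-(isopropylidenedioxy)-4-[(trimethylsilyl)ethynyl]cyclohex-2-en-1-one | O=C1C(I)=C[C@]2(C#C[Si](C)(C)C)OC(C)(C)O[C@@H]2C1 | intermediate
23 | (2E,4E,6R)-N-{(3R,4R)-3,4-(isopropylidenedioxy)-6-oxo-3-[(trimethylsilyl)ethynyl]cyclohex-1-en-1-yl}-2,4,6-trimethyldeca-2,4-dienamide | CCCC[C@@H](C)/C=C(C)/C=C(\C)C(=O)NC1=C[C@]2(C#C[Si](C)(C)C)OC(C)(C)O[C@@H]2CC1=O | intermediate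
24 | (2E,4E,6R)-N-[(3R,4R)-3-ethynyl-3,4-(isopropylidenedioxy)-6-oxocyclohex-1-en-1-yl]-2,4,6-trimethyldeca-2,4-dienamide (not isolated) | CCCC[C@@H](C)/C=C(C)/C=C(\C)C(=O)NC1=C[C@]2(C#C)OC(C)(C)O[C@@H]2CC1=O | intermediate
25 | (2E,4E,6R)-N-[(3R,4R)-3-ethynyl-3,4-dihydroxy-6-oxocyclohex-1-en-1-yl]-2,4,6-trimethyldeca-2,4-dienamide (cis-diol) | CCCC[C@@H](C)/C=C(C)/C=C(\C)C(=O)NC1=C[C@@](O)(C#C)[C@H](O)CC1=O | intermediate
26 | (2E,4E,6R)-N-{(3R,4R)-3,4-dihydroxy-6-oxo-3-[(E)-2-(tributylstannyl)ethenyl]cyclohex-1-en-1-yl}-2,4,6-trimethyldeca-2,4-dienamide (not isolated) | CCCC[C@@H](C)/C=C(C)/C=C(\C)C(=O)NC1=C[C@@](O)(/C=C/[Sn](CCCC)(CCCC)CCCC)[C@H](O)CC1=O | intermediate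
27 | (2E,4E,6R)-N-[(3S,4R)-3,4-dihydroxy-3-{(1E,3E,5E)-7-[(2-hydroxy-5-oxocyclopent-1-en-1-yl)amino]-7-oxohepta-1,3,5-trien-1-yl}-6-oxocyclohex-1-en-1-yl]-2,4,6-trimethyldeca-2,4-dienamide (CNP0117968.3) | CCCC[C@@H](C)/C=C(C)/C=C(\C)C(=O)NC1=C[C@@](O)(/C=C/C=C/C=C/C(=O)NC2=C(O)CCC2=O)[C@H](O)CC1=O | target

## Step count and risks

Total steps: 17 (steps 1–4 upper amide, steps 5–9 lower bromodienamide, steps 10–17 core and endgame).
Longest linear sequence: 8 steps (15 → 27, steps 10–17).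

**Step 13 (the proposed new step).** Risks are trapping at C2 instead of C4, addition of the radical to a second molecule of enone, and conjugate addition of sulfinate to 20. The fallback uses only known reactions, sets out from 20 and comes back to the route at 21.
- Luche reduction of 20 (NaBH4, CeCl3·7H2O, MeOH, −78 °C) gives (4S,5R)-4,5-(isopropylidenedioxy)cyclohex-2-en-1-ol F1; the C1 configuration is immaterial because that carbon is reoxidised later.
- TBDPSCl and imidazole give its tert-butyldiphenylsilyl ether F2.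
- Aqueous AcOH at 40 °C removes the acetonide to give (4S,5R)-1-[(tert-butyldiphenylsilyl)oxy]cyclohex-2-ene-4,5-diol F3.
- MnO2 oxidises only the allylic C4–OH to give (6R)-4-[(tert-butyldiphenylsilyl)oxy]-6-hydroxycyclohex-2-en-1-one F4.
- TBSOTf and 2,6-lutidine give (6R)-6-[(tert-butyldimethylsilyl)oxy]-4-[(tert-butyldiphenylsilyl)oxy]cyclohex-2-en-1-one F5.
- LiC≡CSiMe3 with CeCl3 in THF at −78 °C adds to the ketone anti to the neighbouring C–OTBS bond (polar Felkin–Anh control by the quinic-acid centre) to give (1R,6R)-6-[(tert-butyldimethylsilyl)oxy]-4-[(tert-butyldiphenylsilyl)oxy]-1-[(trimethylsilyl)ethynyl]cyclohex-2-en-1-ol F6.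
- HF·pyridine removes both O-silyl groups and leaves the C-silyl alkyne, giving (1R,6R)-1-[(trimethylsilyl)ethynyl]cyclohex-2-ene-1,4,6-triol F7.
- MnO2 oxidises the remaining allylic alcohol to (4R,5R)-4,5-dihydroxy-4-[(trimethylsilyl)ethynyl]cyclohex-2-en-1-one F8.
- Me2C(OMe)2 with pyridinium tosylate closes the acetonide and gives 21.

**Step 15.** Risks are base-induced opening of the β-alkoxy ketone and a sluggish coupling next to the quaternary carbon. The fallback makes the C–N bond through an azide and then acylates; it sets out from 22 (and from 5 for the acyl partner) and comes back at 23.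
- NaN3 with CuI and MeNHCH2CH2NHMe in EtOH/H2O converts 22 into (4R,5R)-2-azido-4,5-(isopropylidenedioxy)-4-[(trimethylsilyl)ethynyl]cyclohex-2-en-1-one F9.
- Staudinger reduction (PMe3, THF/H2O) gives (4R,5R)-2-amino-4,5-(isopropylidenedioxy)-4-[(trimethylsilyl)ethynyl]cyclohex-2-en-1-one F10.
- In parallel, LiOH hydrolysis of 5 gives (2E,4E,6R)-2,4,6-trimethyldeca-2,4-dienoic acid F11, and (COCl)2 converts it into (2E,4E,6R)-2,4,6-trimethyldeca-2,4-dienoyl chloride F12.
- Acylation of F10 with F12 in pyridine/CH2Cl2 gives 23.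

**Step 17.** Risks are the regiochemistry of hydrostannation beside the free diol, conjugate reduction of the enone, and loss of the stannane or triene. The fallback replaces tin chemistry by alkynyl coupling and net trans-reduction; it sets out from 25 and 14 and comes back at 27.
- Sonogashira coupling of 25 with 14 (Pd(PPh3)4, CuI, i-Pr2NH, THF) gives (2E,4E,6R)-N-[(3R,4R)-3,4-dihydroxy-3-{(3E,5E)-7-[(2-hydroxy-5-oxocyclopent-1-en-1-yl)amino]-7-oxohepta-3,5-dien-1-yn-1-yl}-6-oxocyclohex-1-en-1-yl]-2,4,6-trimethyldeca-2,4-dienamide F13.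
- Ruthenium-catalysed trans-hydrosilylation ([Cp*Ru(MeCN)3]PF6, (EtO)3SiH, CH2Cl2) gives the (1Z)-2-(triethoxysilyl) vinylsilane (2E,4E,6R)-N-[(3R,4R)-3,4-dihydroxy-3-{(1Z,3E,5E)-7-[(2-hydroxy-5-oxocyclopent-1-en-1-yl)amino]-7-oxo-2-(triethoxysilyl)hepta-1,3,5-trien-1-yl}-6-oxocyclohex-1-en-1-yl]-2,4,6-trimethyldeca-2,4-dienamide F14.
- Protodesilylation with CuI and Bu4NF in THF, with retention of geometry, gives 27.

## Further compounds

F1 | step 13 | (4S,5R)-4,5-(isopropylidenedioxy)cyclohex-2-en-1-ol (C1 epimers) | OC1C=C[C@@H]2OC(C)(C)O[C@@H]2C1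
F2 | step 13 | tert-butyldiphenylsilyl ether of F1 | CC(C)(C)[Si](OC1C=C[C@@H]2OC(C)(C)O[C@@H]2C1)(c1ccccc1)c1ccccc1
F3 | step 13 | (4S,5R)-1-[(tert-butyldiphenylsilyl)oxy]cyclohex-2-ene-4,5-diol | CC(C)(C)[Si](OC1C=C[C@H](O)[C@H](O)C1)(c1ccccc1)c1ccccc1
F4 | step 13 | (6R)-4-[(tert-butyldiphenylsilyl)oxy]-6-hydroxycyclohex-2-en-1-one | CC(C)(C)[Si](OC1C=CC(=O)[C@H](O)C1)(c1ccccc1)c1ccccc1
F5 | step 13 | (6R)-6-[(tert-butyldimethylsilyl)oxy]-4-[(tert-butyldiphenylsilyl)oxy]cyclohex-2-en-1-one | CC(C)(C)[Si](OC1C=CC(=O)[C@H](O[Si](C)(C)C(C)(C)C)C1)(c1ccccc1)c1ccccc1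
F6 | step 13 | (1R,6R)-6-[(tert-butyldimethylsilyl)oxy]-4-[(tert-butyldiphenylsilyl)oxy]-1-[(trimethylsilyl)ethynyl]cyclohex-2-en-1-ol | CC(C)(C)[Si](OC1C=C[C@@](O)(C#C[Si](C)(C)C)[C@H](O[Si](C)(C)C(C)(C)C)C1)(c1ccccc1)c1ccccc1
F7 | step 13 | (1R,6R)-1-[(trimethylsilyl)ethynyl]cyclohex-2-ene-1,4,6-triol | OC1C=C[C@@](O)(C#C[Si](C)(C)C)[C@H](O)C1
F8 | step 13 | (4R,5R)-4,5-dihydroxy-4-[(trimethylsilyl)ethynyl]cyclohex-2-en-1-one | O=C1C=C[C@@](O)(C#C[Si](C)(C)C)[C@H](O)C1
F9 | step 15 | (4R,5R)-2-azido-4,5-(isopropylidenedioxy)-4-[(trimethylsilyl)ethynyl]cyclohex-2-en-1-one | [N-]=[N+]=NC1=C[C@]2(C#C[Si](C)(C)C)OC(C)(C)O[C@@H]2CC1=O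
F10 | step 15 | (4R,5R)-2-amino-4,5-(isopropylidenedioxy)-4-[(trimethylsilyl)ethynyl]cyclohex-2-en-1-one | NC1=C[C@]2(C#C[Si](C)(C)C)OC(C)(C)O[C@@H]2CC1=O
F11 | step 15 | (2E,4E,6R)-2,4,6-trimethyldeca-2,4-dienoic acid | CCCC[C@@H](C)/C=C(C)/C=C(\C)C(O)=O
F12 | step 15 | (2E,4E,6R)-2,4,6-trimethyldeca-2,4-dienoyl chloride | CCCC[C@@H](C)/C=C(C)/C=C(\C)C(Cl)=O
F13 | step 17 | (2E,4E,6R)-N-[(3R,4R)-3,4-dihydroxy-3-{(3E,5E)-7-[(2-hydroxy-5-oxocyclopent-1-en-1-yl)amino]-7-oxohepta-3,5-dien-1-yn-1-yl}-6-oxocyclohex-1-en-1-yl]-2,4,6-trimethyldeca-2,4-dienamide | CCCC[C@@H](C)/C=C(C)/C=C(\C)C(=O)NC1=C[C@@](O)(C#C/C=C/C=C/C(=O)NC2=C(O)CCC2=O)[C@H](O)CC1=O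
F14 | step 17 | (2E,4E,6R)-N-[(3R,4R)-3,4-dihydroxy-3-{(1Z,3E,5E)-7-[(2-hydroxy-5-oxocyclopent-1-en-1-yl)amino]-7-oxo-2-(triethoxysilyl)hepta-1,3,5-trien-1-yl}-6-oxocyclohex-1-en-1-yl]-2,4,6-trimethyldeca-2,4-dienamide | CCCC[C@@H](C)/C=C(C)/C=C(\C)C(=O)NC1=C[C@@](O)(/C=C(/C=C/C=C/C(=O)NC2=C(O)CCC2=O)[Si](OCC)(OCC)OCC)[C@H](O)CC1=O
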